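## Retrosynthetic overview

1. The target is cut at the tert-butyl ester and at the C7–C8 bond: α′-alkylation of an (S)-4-alkenylcyclopent-2-enone with a C7 triflate made from cycloheptanone.
2. The cyclopentenone (second ring formed) comes from a catalyst-controlled one-carbon ring expansion of a 3-alkenylcyclobutanone with TMSCHN2, followed by C-to-O silyl shift and dehydrogenation. This step sets C12.
3. The cyclobutanone (first ring formed) comes from dichloroketene [2+2] addition to the terminal alkene of (3E,5S)-deca-1,3-dien-5-yl acetate, then dechlorination.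
4. The dienyl acetate comes from hexanal and but-1-en-3-yne by catalytic asymmetric dienylzinc addition, which sets C15.

Assumption: positions are given in prostaglandin numbering (C1 carboxyl carbon, C8 and C12 the ring carbons bearing the chains, C15 the acetoxy carbon). The target is (8R,12S,13E,15S), i.e. 15-O-acetyl-PGA1.

## Route

Step 1
Reactants: 1 hexanal; 2 but-1-en-3-yne
Product: 5 (3E,5S)-deca-1,3-dien-5-ol, via dienylborane 3 (not isolated), via dienylzinc 4 (not isolated)
Conditions: Cy2BH, toluene, 0 °C to rt; Me2Zn, −78 °C; (+)-MIB (5 mol %), then 1 added slowly, −10 °C; aq NH4Cl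
Reagents that add atoms: none
Why: Alkyne-selective syn hydroboration gives the (E)-dienylborane, boron-to-zinc exchange gives the dienylzinc, and the amino-alcohol-catalysed asymmetric alkenylzinc addition (Oppolzer-type) delivers the dienyl group to the Re face of hexanal, setting C15 as S; (+)-MIB is chosen by analogy with the Si-face preference of (−)-MIB.

Step 2
Reactants: 5 (3E,5S)-deca-1,3-dien-5-ol
Product: 6 (3E,5S)-deca-1,3-dien-5-yl acetate
Conditions: Ac2O, pyridine, DMAP (cat.), CH2Cl2, 0 °C
Reagents that add atoms: acetic anhydride, CC(=O)OC(C)=O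
Why: DMAP-catalysed O-acylation under basic conditions does not touch the C–O bond of the ionisable dienyl carbinol, so C15 is retained and the final acetate is already in place.

Step 3
Reactants: 6 (3E,5S)-deca-1,3-dien-5-yl acetate
Product: 7 (1E,3S)-1-(2,2-dichloro-3-oxocyclobutyl)oct-1-en-3-yl acetate (both epimers at the ring CH)
Conditions: Cl2CHCOCl, Et3N (slow addition), hexane, rt
Reagents that add atoms: dichloroacetyl chloride, O=C(Cl)C(Cl)Cl (reacts as dichloroketene)
Why: Ketene–alkene [2+2] cycloaddition in which the ketene carbonyl carbon bonds to the unhindered terminal CH2 of the diene and the CCl2 carbon to the internal carbon, so the alkenyl chain sits at C3 with the E alkene intact; the ring stereocentre forms unselectively but is erased in step 4.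

Step 4
Reactants: 7 (1E,3S)-1-(2,2-dichloro-3-oxocyclobutyl)oct-1-en-3-yl acetate
Product: 8 (1E,3S)-1-(3-oxocyclobutyl)oct-1-en-3-yl acetate
Conditions: Zn dust, AcOH, rt
Reagents that add atoms: none
Why: Zinc reductive dechlorination of the α,α-dichloroketone through zinc enolates removes both chlorines without touching the allylic acetate and leaves a single 3-substituted cyclobutanone.

Step 5
Reactants: 8 (1E,3S)-1-(3-oxocyclobutyl)oct-1-en-3-yl acetate
Product: 11 (4S)-4-[(1E,3S)-3-acetoxyoct-1-en-1-yl]cyclopent-2-en-1-one, via β-ketosilane 9 (not isolated), via silyl enol ether 10 (not isolated)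
Conditions: Sc(OTf)3 (10 mol %), indane-fused C3-symmetric tris(oxazoline) ligand (12 mol %, antipode chosen by screening to give (S)-10), TMSCHN2 (1.1 equiv), toluene, −40 °C; then solvent switch, IBX·MPO, DMSO, rt
Reagents that add atoms: trimethylsilyldiazomethane, C[Si](C)(C)C=[N+]=[N-]
Why: Proposed new method: the chiral Sc(OTf)3–tris(oxazoline) Lewis acid binds the ketone, TMSCHN2 adds anti to the C3 alkenyl group and the catalyst fixes the configuration of the new C(H)(SiMe3)(N2+) carbon; because only the ring bond antiperiplanar to the departing N2 can shift and the SiMe3 group avoids the scandium-bound oxygen, that configuration decides which of the two diastereotopic CH2 groups undergoes the 1,2-shift, so the ring expansion sets C12 (S); β-ketosilane 9 then undergoes the Sc-promoted 1,3 C-to-O silyl shift to enol silane 10, which blocks a second homologation and places the double bond so that IBX·MPO dehydrogenation (a metal-free Saegusa–Ito equivalent) gives the C10–C11 enone without a palladium species that could scramble the allylic acetate; the closest known reactions are the racemic Sc(OTf)3-catalysed TMSCHN2 homologation of cyclobutanones to enol silanes (Tiffeneau–Demjanov-type diazoalkane ring expansion) and chiral scandium–oxazoline-catalysed enantioselective insertions of aryldiazomethanes, and what is new is using such a catalyst to differentiate the α-carbons of a 3-substituted cyclobutanone.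

Step 6
Reactants: 12 cycloheptanone
Product: 13 oxocan-2-one
Conditions: mCPBA, CF3CO2H (cat.), CH2Cl2, rt
Reagents that add atoms: 3-chloroperbenzoic acid, O=C(OO)c1cccc(Cl)c1
Why: Baeyer–Villiger oxidation of a symmetrical ketone, so there is no regiochemical issue, gives the eight-membered lactone that carries C1–C7 at the right oxidation levels.

Step 7
Reactants: 13 oxocan-2-one
Product: 14 tert-butyl 7-hydroxyheptanoate
Conditions: KOtBu, t-BuOH/THF, rt; aq NH4Cl
Reagents that add atoms: potassium tert-butoxide, CC(C)(C)[O-].[K+]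
Why: Acyl substitution by tert-butoxide opens the strained medium-ring lactone (transesterification), and the bulky ester resists re-lactonisation and later enolate attack.

Step 8
Reactants: 14 tert-butyl 7-hydroxyheptanoate
Product: 15 tert-butyl 7-(trifluoromethylsulfonyloxy)heptanoate
Conditions: Tf2O, 2,6-lutidine, CH2Cl2, −78 °C; short silica plug, used at once
Reagents that add atoms: trifluoromethanesulfonic anhydride, O=S(=O)(OS(=O)(=O)C(F)(F)F)C(F)(F)F
Why: O-sulfonylation of the primary alcohol gives an alkyl triflate reactive enough to alkylate a ketone enolate at −78 °C, which the corresponding iodide is not.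

Step 9
Reactants: 11 (4S)-4-[(1E,3S)-3-acetoxyoct-1-en-1-yl]cyclopent-2-en-1-one; 15 tert-butyl 7-(trifluoromethylsulfonyloxy)heptanoate
Product: 17 tert-butyl 7-[(1R,2S)-2-[(1E,3S)-3-acetoxyoct-1-en-1-yl]-5-oxocyclopent-3-en-1-yl]heptanoate, via lithium dienolate 16 (not isolated)
Conditions: LiN(SiMe3)2 (1.0 equiv), THF, −78 °C; then 15, −78 to −60 °C; AcOH quench at −78 °C
Reagents that add atoms: none
Why: Kinetic α′-deprotonation gives the cross-conjugated lithium dienolate, which is C-alkylated by the primary triflate on the face anti to the C12 alkenyl group (enolate alkylation), setting C8 (R) trans to C12, which is also the thermodynamic arrangement; the acetate and tert-butyl ester are far less acidic and tolerate one equivalent of base at this temperature.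

Step 10
Reactants: 17 tert-butyl 7-[(1R,2S)-2-[(1E,3S)-3-acetoxyoct-1-en-1-yl]-5-oxocyclopent-3-en-1-yl]heptanoate
Product: 18 7-[(1R,2S)-2-[(1E,3S)-3-acetoxyoct-1-en-1-yl]-5-oxocyclopent-3-en-1-yl]heptanoic acid (target)
Conditions: CF3CO2H/CH2Cl2 (1:4), 0 °C; toluene azeotrope
Reagents that add atoms: none
Why: Acid-catalysed E1 cleavage of the tert-butyl ester releases isobutene; the 4,5-disubstituted cyclopentenone is acid-stable (it is base that isomerises it), and the acetate and all three stereocentres are not involved.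

## Compound list

1 | hexanal | CCCCCC=O | starting material
2 | but-1-en-3-yne | C=CC#C | starting material
3 | (E)-buta-1,3-dien-1-yl(dicyclohexyl)borane | C=C/C=C/B(C1CCCCC1)C1CCCCC1 | intermediate
4 | (E)-buta-1,3-dien-1-yl(methyl)zinc | C=C/C=C/[Zn]C | intermediate
5 | (3E,5S)-deca-1,3-dien-5-ol | CCCCC[C@@H](/C=C/C=C)O | intermediate
6 | (3E,5S)-deca-1,3-dien-5-yl acetate | CCCCC[C@@H](/C=C/C=C)OC(C)=O | intermediate
7 | (1E,3S)-1-(2,2-dichloro-3-oxocyclobutyl)oct-1-en-3-yl acetate, both epimers at the ring CH | CCCCC[C@@H](/C=C/C1CC(=O)C1(Cl)Cl)OC(C)=O | intermediate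
8 | (1E,3S)-1-(3-oxocyclobutyl)oct-1-en-3-yl acetate | CCCCC[C@@H](/C=C/C1CC(=O)C1)OC(C)=O | intermediate
9 | (1E,3S)-1-[(1R)-3-oxo-4-(trimethylsilyl)cyclopentyl]oct-1-en-3-yl acetate, silyl-bearing carbon undefined | CCCCC[C@@H](/C=C/[C@H]1CC([Si](C)(C)C)C(=O)C1)OC(C)=O | intermediate
10 | (1E,3S)-1-[(1S)-3-(trimethylsilyloxy)cyclopent-3-en-1-yl]oct-1-en-3-yl acetate | CCCCC[C@@H](/C=C/[C@H]1CC=C(O[Si](C)(C)C)C1)OC(C)=O | intermediate
11 | (4S)-4-[(1E,3S)-3-acetoxyoct-1-en-1-yl]cyclopent-2-en-1-one | CCCCC[C@@H](/C=C/[C@H]1C=CC(=O)C1)OC(C)=O | intermediate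
12 | cycloheptanone | O=C1CCCCCC1 | starting material
13 | oxocan-2-one | O=C1CCCCCCO1 | intermediate
14 | tert-butyl 7-hydroxyheptanoate | CC(C)(C)OC(=O)CCCCCCO | intermediate
15 | tert-butyl 7-(trifluoromethylsulfonyloxy)heptanoate | CC(C)(C)OC(=O)CCCCCCOS(=O)(=O)C(F)(F)F | intermediate
16 | lithium (3S)-3-[(1E,3S)-3-acetoxyoct-1-en-1-yl]cyclopenta-1,4-dien-1-olate | CCCCC[C@@H](/C=C/[C@H]1C=CC(O[Li])=C1)OC(C)=O | intermediate
17 | tert-butyl 7-[(1R,2S)-2-[(1E,3S)-3-acetoxyoct-1-en-1-yl]-5-oxocyclopent-3-en-1-yl]heptanoate | CCCCC[C@@H](/C=C/[C@H]1C=CC(=O)[C@@H]1CCCCCCC(=O)OC(C)(C)C)OC(C)=O | intermediate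
18 | 7-[(1R,2S)-2-[(1E,3S)-3-acetoxyoct-1-en-1-yl]-5-oxocyclopent-3-en-1-yl]heptanoic acid (CNP0281518.1) | CCCCC[C@@H](/C=C/[C@H]1C=CC(=O)[C@@H]1CCCCCCC(=O)O)OC(C)=O | target

## Step count and risk

Total steps: 10. Longest linear sequence: 7 (steps 1, 2, 3, 4, 5, 9, 10); steps 6–8 make the side-chain triflate.

**Step 5 (the new diastereotopic-group-selective ring expansion).** The relay from the diazo-carbon configuration to the migrating CH2 may leak, and an uncatalysed background reaction would lower the dr.

The fallback uses known chemistry only, sets out from 8 and returns at 17; it also bypasses step 9.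
- Ketone 8 is desymmetrised by diastereoselective deprotonation with lithium (R,R)-bis(1-phenylethyl)amide (or its antipode, whichever gives the R enol silane) in THF at −100 °C with Me3SiCl as internal quench. This gives (1E,3S)-1-[(1R)-3-(trimethylsilyloxy)cyclobut-2-en-1-yl]oct-1-en-3-yl acetate F1.
- Anhydrous benzyltrimethylammonium fluoride in THF at −78 °C in the presence of triflate 15 unmasks the enolate and alkylates it anti to the alkenyl group. This gives tert-butyl 7-[(1R,2R)-2-[(1E,3S)-3-acetoxyoct-1-en-1-yl]-4-oxocyclobutyl]heptanoate F2.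
- The known achiral Sc(OTf)3/TMSCHN2 homologation, in which the less substituted CH2 migrates, gives tert-butyl 7-[(1R,5R)-5-[(1E,3S)-3-acetoxyoct-1-en-1-yl]-2-(trimethylsilyloxy)cyclopent-2-en-1-yl]heptanoate F3.
- IBX·MPO dehydrogenation of F3 gives 17.

**Step 9 (α′-alkylation).** Possible problems are O-alkylation, proton transfer to the doubly allylic C12–H, and a [1,5]-hydrogen shift in the cyclopentadienolate if the mixture warms.

The fallback sets out from 11 and 14 and returns at 17.
- Alcohol 14 is oxidised with Dess–Martin periodinane to tert-butyl 7-oxoheptanoate F4.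
- Enolate 16, made as in step 9, is trapped at −78 °C by the much faster aldol addition to F4. This gives tert-butyl 7-hydroxy-7-[trans-2-((1E,3S)-3-acetoxyoct-1-en-1-yl)-5-oxocyclopent-3-en-1-yl]heptanoate (ring configuration as in 17, both C7 epimers) F5.
- PhOC(S)Cl with pyridine and DMAP gives the O-phenyl thionocarbonate of F5 F6.
- Barton–McCombie deoxygenation (Bu3SnH, Et3B/air, toluene, rt) gives 17.
- If enolate generation itself fails, the step 5 fallback reaches 17 without an enone enolate.

**Step 3 (dichloroketene [2+2] on an ionisable dienyl acetate).** Ketene oligomerisation or attack at the wrong alkene would lower the yield.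

The fallback sets out from 6 and returns at 8, bypassing step 4.
- The keteniminium salt from N,N-dimethylacetamide, Tf2O and 2,4,6-collidine (1,2-dichloroethane, 80 °C) adds stepwise to the terminal alkene. This gives N,N-dimethyl-3-[(1E,3S)-3-acetoxyoct-1-en-1-yl]cyclobutan-1-iminium triflate F7.
- Aqueous NaHCO3 hydrolyses F7 to 8.
- It is not the first choice because the cationic intermediate can be intercepted by the neighbouring acetate.

## Further compounds

F1 | step 5 | (1E,3S)-1-[(1R)-3-(trimethylsilyloxy)cyclobut-2-en-1-yl]oct-1-en-3-yl acetate | CCCCC[C@@H](/C=C/[C@@H]1C=C(O[Si](C)(C)C)C1)OC(C)=O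
F2 | step 5 | tert-butyl 7-[(1R,2R)-2-[(1E,3S)-3-acetoxyoct-1-en-1-yl]-4-oxocyclobutyl]heptanoate | CCCCC[C@@H](/C=C/[C@H]1CC(=O)[C@@H]1CCCCCCC(=O)OC(C)(C)C)OC(C)=O
F3 | step 5 | tert-butyl 7-[(1R,5R)-5-[(1E,3S)-3-acetoxyoct-1-en-1-yl]-2-(trimethylsilyloxy)cyclopent-2-en-1-yl]heptanoate | CCCCC[C@@H](/C=C/[C@H]1CC=C(O[Si](C)(C)C)[C@@H]1CCCCCCC(=O)OC(C)(C)C)OC(C)=O
F4 | step 9 | tert-butyl 7-oxoheptanoate | CC(C)(C)OC(=O)CCCCCC=O
F5 | step 9 | tert-butyl 7-hydroxy-7-[trans-2-((1E,3S)-3-acetoxyoct-1-en-1-yl)-5-oxocyclopent-3-en-1-yl]heptanoate, ring configuration as in 17, both C7 epimers | CCCCC[C@@H](/C=C/[C@H]1C=CC(=O)[C@@H]1C(O)CCCCCC(=O)OC(C)(C)C)OC(C)=O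
F6 | step 9 | O-phenyl thionocarbonate of F5 | CCCCC[C@@H](/C=C/[C@H]1C=CC(=O)[C@@H]1C(OC(=S)Oc1ccccc1)CCCCCC(=O)OC(C)(C)C)OC(C)=O
F7 | step 3 | N,N-dimethyl-3-[(1E,3S)-3-acetoxyoct-1-en-1-yl]cyclobutan-1-iminium triflate | CCCCC[C@@H](/C=C/C1CC(=[N+](C)C)C1)OC(C)=O.[O-]S(=O)(=O)C(F)(F)F
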